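## The problem

The target is an unsymmetrical near-dimer: two 3,4-dihydro-2H-pyran rings, each fused through its oxygen-bearing and C4-bearing sp2 carbons to a methyl-substituted tropolone, are linked from pyran C2 to pyran C2 by an (E,E)-buta-1,3-diene. It holds three stereocentres: C2 and C3 of the left pyran (2R,3R, substituents trans) and C2 of the right pyran (R). The right centre lies five bonds away across the flat diene and needs its own source of absolute configuration, whereas inside the left ring C3 can govern C2 because the trans-diequatorial arrangement is the stable one. Each C2–O bond is an allylic ether of a vinylogous acid (the ring oxygen sits on tropone C4) and becomes dienylic once the halves are joined, so acids, Lewis acids and zerovalent palladium can ionise it; the diene should therefore be completed late, stereospecifically and without such reagents. The tropolones are acidic chelators that must stay masked through every organometallic step and be released at the end without acid. No tropolone with this pattern (oxygen at tropone C1, C2 and C4, carbon at C5, methyl at C6) can be bought, so the seven-membered ring has to be made, preferably once, as a building block for both halves. The feature that invites a strain-release closure is that C2 and C4 of the left pyran are 1,3-related through the methyl-bearing C3: bonding them gives a cyclopropane on tropone C5 whose C2–C4 bond is flanked by a vinyl group (allyl-cation side) and by the tropone (carbanion side), with the hydroxyl on tropone C4 placed to close the six-membered ring on C2.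

## Retrosynthesis

**Unmasking.** Target 34 is traced to its bis(methyl ether) 33 by cutting two O–CH3 bonds. Methyl is the tropolone mask expected to survive zinc carbenoids, divalent chromium, fluoride, palladium and copper, which a silyl, acyl or acetal group would not all do. The forward step has to cleave two vinylogous methyl esters without acid.

**Diene.** The central C–C single bond of the diene in 33 is cut, giving alkenyl iodide 19 (left) and alkenylstannane 32 (right). Cutting a C=C bond instead would need an epimerisable 2-formylpyran on one side and an allylic ylide or sulfone with a β-leaving group on the other. The chosen cut joins two preformed (E)-alkenes with retention and splits the molecule into halves of similar size. The forward union must run without zerovalent palladium, which a copper carboxylate allows.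

**Left pyran.** Iodide 19 comes from alkenylsilane 18 (C–I for C–Si). In 18 the O1–C2 bond is cut and C2 is reconnected to C4, which turns the pyran into the vinylcyclopropane of hydroxytropone 17. The neighbouring cut, O1–C2 with a leaving group on an open chain, would need two stereocentres built on an acyclic chain. The cyclopropane hides C2 and C3 in a ring that one enantioselective cyclopropanation delivers, and it is an isomer of the product, so nothing is lost on closure. The forward reaction must break the C2–C4 bond heterolytically and deliver the ring oxygen to C2 trans to the methyl group.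

**Cyclopropane.** Hydroxytropone 17 is the fluoride-unmasked form of silylethyl ether 16. Its (E)-alkenylsilane is cut at the C=C bond to aldehyde 14 and (dibromomethyl)trimethylsilane 15, and 14 comes from cyclopropylmethanol 13. Cutting both ring bonds of the methyl-bearing carbon in 13 leads to (E)-allylic alcohol 11 and 1,1-diiodoethane 12; the hydroxyl is the handle for a directed, enantioselective carbenoid addition. Alcohol 11 is divided at the tropone–alkene bond into bromotropone 9 and hydroxypropenylstannane 10.

**Right half.** Stannane 32 is cut at its C=C bond to aldehyde 27 and (dibromomethyl)tributylstannane 31, the latter from dibromomethane 28 and tributyltin chloride 29 through 30. Aldehyde 27 comes from alcohol 26 and trityl ether 25. Cutting O1–C2 of 25 gives hydroxytropone alcohol 24, to be closed with inversion; 24 is the unmasked form of 23. Cutting the CH2–tropone bond of 23 returns bromotropone 9 and the alkene 21 (through borane 22), which is the trityl ether of (S)-but-3-ene-1,2-diol 20. The stereocentre is bought, and one tropone serves both halves.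

**Tropone.** Methyl ether 9 comes from bromotropolone 8. The brominated carbon of 8 is treated as a one-carbon insert between the methyl-bearing and the oxygen-bearing carbon of a six-membered ring. This leads through dione 7 and diol 6 to dibromocyclopropane 5, then to Birch diene 4, aryl ether 3, and finally 2-methylphenol 1 and 2-(trimethylsilyl)ethanol 2. Against cycloaddition or condensation routes to the seven-membered ring, this one places bromine exactly where both side chains are needed and brings the ring oxygen already masked with a fluoride-labile group.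

## Roads not taken

**Alternative 1:** The cut is made at C2–C3 of both pyrans at once. Forward, the precursor of A1 is a tartrate-derived hexa-1,5-diene-3,4-diol whose alkene termini are enol ethers of the bromo-methoxytropone and whose hydroxyls carry a propionate and an acetate. It is doubly enolised and silylated, and two chair Ireland–Claisen shifts give dienyl diacid A1 with all three stereocentres and the (E,E)-diene.
- Merits: one cheap template sets every stereocentre, and the diene geometry follows from the chair.
- Weak points: two different esters must be enolised with defined geometry by a strong amide base in the presence of two bromotropone vinylogous esters; aryloxyvinyl ethers of defined geometry are hard to make; A1 carries β-aryloxy acids prone to elimination; and no ring is closed, so each pyran still needs a carboxyl carbon reduced and joined to a C–Br carbon on a dienylic bis-ether.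
- Comparison: A1 is better in stereochemical economy and forms the diene without tin. The chosen plan sets against this that every bond to the tropone is made by cross-coupling on simple bromide 9, each ring is closed at fragment stage, and no strong base meets a tropone.

**Alternative 2:** The cut removes two ring bonds of the right tropolone. Forward, dihydropyran keto-aldehyde A3 reacts with methoxy ketophosphonate A4: Horner–Wadsworth–Emmons olefination of the formyl group, then aldol condensation of the new methyl ketone with the acetyl group, closes the seven-membered ring to A2.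
- Merits: the methoxy group is placed without any regiochemical question, which step 6 of the chosen route cannot claim; no dissolving metal, carbene or osmium is needed; and A2 is the silyl analogue of 25.
- Weak points: A3 is a push–pull diacyl enol ether that is not trivial to make with its stereocentre; the olefination must give the (Z)-enone for closure; condensation to a monocyclic, fully unsaturated seven-membered ring is demanding; and the left half needs a different, trans-disubstituted keto-aldehyde, so two pyran syntheses and two annulations result, with the diene still unsolved.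
- Comparison: Alternative 2 may be shorter for the right half and is cleaner on O-methyl regiochemistry. The chosen plan sets against this one common tropone made by a known ring expansion and a left ring closure in which C3 controls C2.

**Alternative 3:** The cut is O1–C2 of the right pyran in the last skeletal step. Forward, the precursor of A5 carries the finished left pyran, a bis-allylic alcohol and a free hydroxytropone. A π-acid such as PdCl2(MeCN)2 promotes syn addition of the tropone hydroxyl to the remote alkene carbon with loss of the hydroxyl, giving A5, which is identical with 33.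
- Merits: ring and conjugated diene appear together, so the dienylic ethers exist only at the very end; the carbinol is easy to set; no stoichiometric tin or copper is used; and the fragments are joined by carbonyl addition.
- Weak points: the bis-allylic alcohol can also ionise toward the left alkene, where the left C2–O bond would be expelled or epimerised by the same catalyst; chirality transfer needs a single alkene geometry; and right C2 has no neighbouring centre to correct erosion.
- Comparison: Alternative 3 is more convergent, and its endgame equals that of the chosen plan. The chosen plan sets against this that right C2 is fixed by an SN2 inversion from diol 20 while nothing else can ionise, and that the diene geometry is inherited from two isolated (E)-alkenes.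

Key step: step 12

Assumption: O-methylation of tropolone 8 is taken to give two separable regioisomers. The route is written for 9 (methoxy on the carbon next to C3–H), and the other isomer would converge on the same tropolone in step 23.

Assumption: compounds 1, 2, 10, 12, 15, 20, 28 and 29 are taken as purchasable.

Step 1
Reactants: 1 2-methylphenol; 2 2-(trimethylsilyl)ethanol
Product: 3 1-methyl-2-[2-(trimethylsilyl)ethoxy]benzene
Conditions: PPh3, DIAD, THF, 0 °C → rt
Reagents that add atoms: none
Why: Mitsunobu etherification of a phenol with a primary alcohol; the silylethyl group is a plain alkyl ether towards dissolving metal and becomes fluoride-labile once it sits on the tropone as a vinylogous ester.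

Step 2
Reactants: 3 1-methyl-2-[2-(trimethylsilyl)ethoxy]benzene
Product: 4 1-methyl-2-[2-(trimethylsilyl)ethoxy]cyclohexa-1,4-diene
Conditions: Li, NH3 (l), t-BuOH, THF, −78 °C; then NH4Cl
Reagents that add atoms: none
Why: Birch reduction of an ortho-alkyl aryl ether gives the 2,5-dihydro product, in which the alkoxy and methyl groups share one tetrasubstituted enol-ether double bond.

Step 3
Reactants: 4 1-methyl-2-[2-(trimethylsilyl)ethoxy]cyclohexa-1,4-diene
Product: 5 racemic cis-fused 7,7-dibromo-1-methyl-6-[2-(trimethylsilyl)ethoxy]bicyclo[4.1.0]hept-3-ene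
Conditions: CHBr3, KOt-Bu, pentane, −10 → 0 °C
Reagents that add atoms: bromoform, BrC(Br)Br
Why: Dibromocarbene adds to the electron-rich tetrasubstituted enol ether in preference to the isolated disubstituted alkene; the ring fusion can only be cis, and both stereocentres vanish in step 5.

Step 4
Reactants: 5 racemic cis-fused 7,7-dibromo-1-methyl-6-[2-(trimethylsilyl)ethoxy]bicyclo[4.1.0]hept-3-ene
Product: 6 racemic 7,7-dibromo-1-methyl-6-[2-(trimethylsilyl)ethoxy]bicyclo[4.1.0]heptane-3,4-diol (cis-diol, anti to the dibromomethylene bridge)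
Conditions: OsO4 (2 mol %), NMO, acetone/H2O, rt
Reagents that add atoms: N-methylmorpholine N-oxide, C[N+]1([O-])CCOCC1; water, O (oxygen delivered through OsO4, O=[Os](=O)(=O)=O)
Why: Catalytic syn-dihydroxylation of the remaining alkene from the face away from the endo bromine; the diol configuration is immaterial because both carbinols are oxidised next.

Step 5
Reactants: 6 racemic 7,7-dibromo-1-methyl-6-[2-(trimethylsilyl)ethoxy]bicyclo[4.1.0]heptane-3,4-diol
Product: 8 5-bromo-2-hydroxy-6-methyl-4-[2-(trimethylsilyl)ethoxy]cyclohepta-2,4,6-trien-1-one, via the bicyclic 1,2-dione 7 (not isolated)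
Conditions: TFAA, DMSO, CH2Cl2, −78 °C; then Et3N, −78 °C → rt
Reagents that add atoms: none
Why: Swern-type oxidation gives dione 7, which enolises towards both ring-fusion carbons; the resulting norcaradiene opens electrocyclically to a 7,7-dibromocycloheptatriene that ionises and loses HBr. This is the known gem-dibromocyclopropane route to bromotropolones and leaves bromine on the inserted carbon between the methyl- and alkoxy-bearing carbons.

Step 6
Reactants: 8 5-bromo-2-hydroxy-6-methyl-4-[2-(trimethylsilyl)ethoxy]cyclohepta-2,4,6-trien-1-one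
Product: 9 5-bromo-2-methoxy-6-methyl-4-[2-(trimethylsilyl)ethoxy]cyclohepta-2,4,6-trien-1-one
Conditions: MeI, K2CO3, acetone, 50 °C; chromatographic removal of the O-methyl regioisomer
Reagents that add atoms: iodomethane, CI
Why: O-Alkylation of the tropolonate; the methyl ether masks the chelating unit for all later metal-mediated steps.

Step 7
Reactants: 9 5-bromo-2-methoxy-6-methyl-4-[2-(trimethylsilyl)ethoxy]cyclohepta-2,4,6-trien-1-one; 10 (E)-3-(tributylstannyl)prop-2-en-1-ol
Product: 11 5-[(E)-3-hydroxyprop-1-en-1-yl]-2-methoxy-6-methyl-4-[2-(trimethylsilyl)ethoxy]cyclohepta-2,4,6-trien-1-one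
Conditions: Pd2(dba)3 (5 mol %), AsPh3, CuI, NMP, 50 °C
Reagents that add atoms: none
Why: Stille coupling at the electron-poor alkenyl-type bromide of the tropone under neutral, fluoride-free conditions; alkene geometry is retained and the free hydroxyl is tolerated.

Step 8
Reactants: 11 5-[(E)-3-hydroxyprop-1-en-1-yl]-2-methoxy-6-methyl-4-[2-(trimethylsilyl)ethoxy]cyclohepta-2,4,6-trien-1-one; 12 1,1-diiodoethane
Product: 13 5-[(1S,2S,3R)-2-(hydroxymethyl)-3-methylcyclopropyl]-2-methoxy-6-methyl-4-[2-(trimethylsilyl)ethoxy]cyclohepta-2,4,6-trien-1-one (methyl cis to the tropone ring, hydroxymethyl trans to both)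
Conditions: Et2Zn, CH3CHI2, (4R,5R)-2-butyl-N,N,N',N'-tetramethyl-1,3,2-dioxaborolane-4,5-dicarboxamide, CH2Cl2, −10 °C → rt
Reagents that add atoms: none
Why: Directed asymmetric Simmons–Smith (Charette) cyclopropanation: the zinc alkoxide bound to the (4R,5R)-dioxaborolane takes the 1-iodoethylzinc carbenoid on the alkene face that gives (1S,2S)-cyclopropylmethanols from (E)-3-arylallyl alcohols. The carbenoid methyl settles anti to the hydroxymethyl arm and cis to the tropone, which fixes the future C3 of the left pyran.

Step 9
Reactants: 13 5-[(1S,2S,3R)-2-(hydroxymethyl)-3-methylcyclopropyl]-2-methoxy-6-methyl-4-[2-(trimethylsilyl)ethoxy]cyclohepta-2,4,6-trien-1-one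
Product: 14 5-[(1S,2S,3R)-2-formyl-3-methylcyclopropyl]-2-methoxy-6-methyl-4-[2-(trimethylsilyl)ethoxy]cyclohepta-2,4,6-trien-1-one
Conditions: Dess–Martin periodinane, NaHCO3, CH2Cl2, 0 °C → rt
Reagents that add atoms: none
Why: Buffered Dess–Martin oxidation of a primary alcohol; the formyl group is already trans to both neighbours, so there is no drive to epimerise.

Step 10
Reactants: 14 5-[(1S,2S,3R)-2-formyl-3-methylcyclopropyl]-2-methoxy-6-methyl-4-[2-(trimethylsilyl)ethoxy]cyclohepta-2,4,6-trien-1-one; 15 (dibromomethyl)trimethylsilane
Product: 16 2-methoxy-6-methyl-5-[(1S,2S,3S)-2-methyl-3-[(E)-2-(trimethylsilyl)ethenyl]cyclopropyl]-4-[2-(trimethylsilyl)ethoxy]cyclohepta-2,4,6-trien-1-one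
Conditions: CrCl2, THF, rt
Reagents that add atoms: none
Why: Takai–Utimoto olefination: the geminal dichromium species formed from 15 and divalent chromium adds to the aldehyde and eliminates to the (E)-alkenylsilane; the reagent is selective for aldehydes and should leave the tropone alone.

Step 11
Reactants: 16 2-methoxy-6-methyl-5-[(1S,2S,3S)-2-methyl-3-[(E)-2-(trimethylsilyl)ethenyl]cyclopropyl]-4-[2-(trimethylsilyl)ethoxy]cyclohepta-2,4,6-trien-1-one
Product: 17 4-hydroxy-2-methoxy-6-methyl-5-[(1S,2S,3S)-2-methyl-3-[(E)-2-(trimethylsilyl)ethenyl]cyclopropyl]cyclohepta-2,4,6-trien-1-one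
Conditions: Bu4NF, THF, 0 °C; NaH2PO4 buffer
Reagents that add atoms: none
Why: Fluoride-induced fragmentation of the 2-(trimethylsilyl)ethyl group, as for the corresponding esters, releases ethene and the vinylogous acid; the alkenylsilane and the methyl ether are inert at 0 °C.

Step 12
Reactants: 17 4-hydroxy-2-methoxy-6-methyl-5-[(1S,2S,3S)-2-methyl-3-[(E)-2-(trimethylsilyl)ethenyl]cyclopropyl]cyclohepta-2,4,6-trien-1-one
Product: 18 (2R,3R)-8-methoxy-3,5-dimethyl-2-[(E)-2-(trimethylsilyl)ethenyl]-3,4-dihydrocyclohepta[b]pyran-7(2H)-one
Conditions: Pd(PPh3)4 (10 mol %), degassed THF, 50 °C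
Reagents that add atoms: none
Why: Proposed new method: zerovalent palladium binds the silylvinyl group and cleaves, by SN2'-type oxidative addition, the cyclopropane bond between the vinyl-bearing and the tropone-bearing carbon, the one bond whose rupture leaves an η3-allylpalladium cation and a carbanion on the future C4 that is delocalised through the tropone (C5=C4, C3=C2, C1=O); the closest known reactions are the palladium-catalysed opening of vinylcyclopropanes with geminal acceptors to zwitterionic allyl complexes and the intramolecular Tsuji–Trost etherification of phenols. The adjacent hydroxyl, a vinylogous acid, protonates this carbanion, so C4 becomes CH2 and an oxide is released next to the allyl unit before C–C recombination to a cyclopentene can compete. The oxide attacks the allyl terminus remote from silicon in a 6-exo closure (the allyl unit stays outside the new ring), forming O1–C2 and the left pyran; attack at the silylated terminus would need an eight-membered ring and is also disfavoured sterically and electronically. C3 is untouched and keeps the configuration set in step 8. C2 is formed with net retention (oxidative addition with inversion, outer-sphere attack of the soft oxide anti to palladium), which places the alkenyl group trans to the C3 methyl; because the product is itself an allylic ether of an acidic hydroxytropone, reversible re-ionisation should drain any cis isomer into the trans-diequatorial pyran. The syn-allyl geometry gives the (E)-alkenylsilane. Loss of ring strain and return to a neutral tropone drive the isomerisation, and no base is added because an oxide formed beforehand would make the tropone a poorer acceptor.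

Step 13
Reactants: 18 (2R,3R)-8-methoxy-3,5-dimethyl-2-[(E)-2-(trimethylsilyl)ethenyl]-3,4-dihydrocyclohepta[b]pyran-7(2H)-one
Product: 19 (2R,3R)-2-[(E)-2-iodoethenyl]-8-methoxy-3,5-dimethyl-3,4-dihydrocyclohepta[b]pyran-7(2H)-one
Conditions: NIS, 2,6-lutidine, (CF3)2CHOH, 0 °C
Reagents that add atoms: N-iodosuccinimide, O=C1CCC(=O)N1I
Why: Ipso-iododesilylation of an (E)-alkenylsilane proceeds with retention of geometry; the lutidine buffer keeps the medium from ionising the allylic ether.

Step 14
Reactants: 20 (S)-but-3-ene-1,2-diol
Product: 21 (S)-1-(trityloxy)but-3-en-2-ol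
Conditions: Ph3CCl, Et3N, DMAP (cat.), CH2Cl2, 0 °C → rt
Reagents that add atoms: trityl chloride, ClC(c1ccccc1)(c1ccccc1)c1ccccc1
Why: Tritylation is selective for the primary hydroxyl; the trityl ether is inert to borane, base, fluoride and Mitsunobu reagents.

Step 15
Reactants: 21 (S)-1-(trityloxy)but-3-en-2-ol; 9 5-bromo-2-methoxy-6-methyl-4-[2-(trimethylsilyl)ethoxy]cyclohepta-2,4,6-trien-1-one
Product: 23 5-[(3S)-3-hydroxy-4-(trityloxy)butyl]-2-methoxy-6-methyl-4-[2-(trimethylsilyl)ethoxy]cyclohepta-2,4,6-trien-1-one, via the B-alkyl-9-BBN adduct 22 (not isolated)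
Conditions: 9-BBN (2.2 equiv), THF, 0 °C → rt; then 9, Pd(OAc)2, SPhos, K3PO4, THF/H2O, 60 °C
Reagents that add atoms: none
Why: Anti-Markovnikov hydroboration of the terminal alkene (the second equivalent of borane masks the hydroxyl as a borinate), then B-alkyl Suzuki–Miyaura coupling with a ligand suited to doubly ortho-substituted bromides; the stereocentre is not involved.

Step 16
Reactants: 23 5-[(3S)-3-hydroxy-4-(trityloxy)butyl]-2-methoxy-6-methyl-4-[2-(trimethylsilyl)ethoxy]cyclohepta-2,4,6-trien-1-one
Product: 24 4-hydroxy-5-[(3S)-3-hydroxy-4-(trityloxy)butyl]-2-methoxy-6-methylcyclohepta-2,4,6-trien-1-one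
Conditions: Bu4NF, THF, 0 °C; NaH2PO4 buffer
Reagents that add atoms: none
Why: The same fluoride-induced loss of the silylethyl group as in step 11; the trityl ether is not affected.

Step 17
Reactants: 24 4-hydroxy-5-[(3S)-3-hydroxy-4-(trityloxy)butyl]-2-methoxy-6-methylcyclohepta-2,4,6-trien-1-one
Product: 25 (2R)-8-methoxy-5-methyl-2-[(trityloxy)methyl]-3,4-dihydrocyclohepta[b]pyran-7(2H)-one
Conditions: PPh3, DIAD, THF (high dilution), 0 °C → rt
Reagents that add atoms: none
Why: Intramolecular Mitsunobu etherification: the acidic hydroxytropone displaces the activated secondary alcohol in a 6-exo-tet SN2 step with inversion, turning the (S)-carbinol into (R)-C2; only the oxygen next to the side chain can reach.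

Step 18
Reactants: 25 (2R)-8-methoxy-5-methyl-2-[(trityloxy)methyl]-3,4-dihydrocyclohepta[b]pyran-7(2H)-one
Product: 26 (2R)-2-(hydroxymethyl)-8-methoxy-5-methyl-3,4-dihydrocyclohepta[b]pyran-7(2H)-one
Conditions: TsOH·H2O (cat.), MeOH/CH2Cl2, rt
Reagents that add atoms: none
Why: Acid-catalysed transfer of the trityl cation to methanol; at this stage C2–O is a non-allylic ether and the methyl ether can only exchange with the solvent.

Step 19
Reactants: 26 (2R)-2-(hydroxymethyl)-8-methoxy-5-methyl-3,4-dihydrocyclohepta[b]pyran-7(2H)-one
Product: 27 (2R)-8-methoxy-5-methyl-7-oxo-2,3,4,7-tetrahydrocyclohepta[b]pyran-2-carbaldehyde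
Conditions: Dess–Martin periodinane, NaHCO3, CH2Cl2, 0 °C
Reagents that add atoms: none
Why: Buffered Dess–Martin oxidation; the α-alkoxy aldehyde is used directly to avoid enolisation.

Step 20
Reactants: 28 dibromomethane; 29 tributyltin chloride
Product: 31 (dibromomethyl)tributylstannane, via dibromomethyllithium 30 (not isolated)
Conditions: LiN(i-Pr)2, THF, −95 °C; then Bu3SnCl, −95 → −78 °C
Reagents that add atoms: none
Why: Deprotonation of dibromomethane to the carbenoid at low temperature and trapping at tin.

Step 21
Reactants: 27 (2R)-8-methoxy-5-methyl-7-oxo-2,3,4,7-tetrahydrocyclohepta[b]pyran-2-carbaldehyde; 31 (dibromomethyl)tributylstannane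
Product: 32 (2R)-8-methoxy-5-methyl-2-[(E)-2-(tributylstannyl)ethenyl]-3,4-dihydrocyclohepta[b]pyran-7(2H)-one
Conditions: CrCl2, LiI, THF/DMF, rt
Reagents that add atoms: none
Why: Takai-type olefination with the stannyl-substituted geminal dichromium reagent gives the (E)-alkenylstannane; the non-basic medium should preserve the α-alkoxy stereocentre, and no palladium is used.

Step 22
Reactants: 19 (2R,3R)-2-[(E)-2-iodoethenyl]-8-methoxy-3,5-dimethyl-3,4-dihydrocyclohepta[b]pyran-7(2H)-one; 32 (2R)-8-methoxy-5-methyl-2-[(E)-2-(tributylstannyl)ethenyl]-3,4-dihydrocyclohepta[b]pyran-7(2H)-one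
Product: 33 (2R,3R)-8-methoxy-2-[(1E,3E)-4-[(2R)-8-methoxy-5-methyl-7-oxo-2,3,4,7-tetrahydrocyclohepta[b]pyran-2-yl]buta-1,3-dien-1-yl]-3,5-dimethyl-3,4-dihydrocyclohepta[b]pyran-7(2H)-one
Conditions: CuTC [Cu(O2CC4H3S), copper thiophene-2-carboxylate] (1.5 equiv), NMP, 0 °C → rt
Reagents that add atoms: none
Why: Copper-mediated Stille-type coupling: the carboxylate moves the alkenyl group from tin to monovalent copper, and the alkenylcopper couples with the alkenyl iodide with retention at both partners; the absence of zerovalent palladium keeps the allylic ethers from ionising.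

Step 23
Reactants: 33 (2R,3R)-8-methoxy-2-[(1E,3E)-4-[(2R)-8-methoxy-5-methyl-7-oxo-2,3,4,7-tetrahydrocyclohepta[b]pyran-2-yl]buta-1,3-dien-1-yl]-3,5-dimethyl-3,4-dihydrocyclohepta[b]pyran-7(2H)-one
Product: 34 (2R,3R)-8-hydroxy-2-[(1E,3E)-4-[(2R)-8-hydroxy-5-methyl-7-oxo-2,3,4,7-tetrahydrocyclohepta[b]pyran-2-yl]buta-1,3-dien-1-yl]-3,5-dimethyl-3,4-dihydrocyclohepta[b]pyran-7(2H)-one (CNP0332980.1)
Conditions: KOH (1 M aq.), THF, 40 °C; then NaH2PO4 buffer
Reagents that add atoms: potassium hydroxide, [K+].[OH-]
Why: Hydrolysis of the two vinylogous methyl esters by addition–elimination at the methoxy-bearing carbon next to each tropone carbonyl; each ring becomes an unreactive tropolonate once its methoxy group is lost, and no acid is present to ionise the dienylic C2–O bonds.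

Compound list

1 | 2-methylphenol | Cc1ccccc1O | starting material
2 | 2-(trimethylsilyl)ethanol | OCC[Si](C)(C)C | starting material
3 | 1-methyl-2-[2-(trimethylsilyl)ethoxy]benzene | Cc1ccccc1OCC[Si](C)(C)C | intermediate
4 | 1-methyl-2-[2-(trimethylsilyl)ethoxy]cyclohexa-1,4-diene | CC1=C(OCC[Si](C)(C)C)CC=CC1 | intermediate
5 | racemic cis-fused 7,7-dibromo-1-methyl-6-[2-(trimethylsilyl)ethoxy]bicyclo[4.1.0]hept-3-ene (one enantiomer drawn) | C[C@]12CC=CC[C@@]1(OCC[Si](C)(C)C)C2(Br)Br | intermediate
6 | racemic 7,7-dibromo-1-methyl-6-[2-(trimethylsilyl)ethoxy]bicyclo[4.1.0]heptane-3,4-diol, cis-diol anti to the bridge (one enantiomer drawn) | C[C@]12C[C@H](O)[C@H](O)C[C@@]1(OCC[Si](C)(C)C)C2(Br)Br | intermediate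
7 | racemic 7,7-dibromo-1-methyl-6-[2-(trimethylsilyl)ethoxy]bicyclo[4.1.0]heptane-3,4-dione (one enantiomer drawn) | C[C@]12CC(=O)C(=O)C[C@@]1(OCC[Si](C)(C)C)C2(Br)Br | intermediate
8 | 5-bromo-2-hydroxy-6-methyl-4-[2-(trimethylsilyl)ethoxy]cyclohepta-2,4,6-trien-1-one | Cc1cc(=O)c(O)cc(OCC[Si](C)(C)C)c1Br | intermediate
9 | 5-bromo-2-methoxy-6-methyl-4-[2-(trimethylsilyl)ethoxy]cyclohepta-2,4,6-trien-1-one | Cc1cc(=O)c(OC)cc(OCC[Si](C)(C)C)c1Br | intermediate
10 | (E)-3-(tributylstannyl)prop-2-en-1-ol | CCCC[Sn](CCCC)(CCCC)/C=C/CO | starting material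
11 | 5-[(E)-3-hydroxyprop-1-en-1-yl]-2-methoxy-6-methyl-4-[2-(trimethylsilyl)ethoxy]cyclohepta-2,4,6-trien-1-one | Cc1cc(=O)c(OC)cc(OCC[Si](C)(C)C)c1/C=C/CO | intermediate
12 | 1,1-diiodoethane | CC(I)I | starting material
13 | 5-[(1S,2S,3R)-2-(hydroxymethyl)-3-methylcyclopropyl]-2-methoxy-6-methyl-4-[2-(trimethylsilyl)ethoxy]cyclohepta-2,4,6-trien-1-one | Cc1cc(=O)c(OC)cc(OCC[Si](C)(C)C)c1[C@H]1[C@@H](C)[C@@H]1CO | intermediate
14 | 5-[(1S,2S,3R)-2-formyl-3-methylcyclopropyl]-2-methoxy-6-methyl-4-[2-(trimethylsilyl)ethoxy]cyclohepta-2,4,6-trien-1-one | Cc1cc(=O)c(OC)cc(OCC[Si](C)(C)C)c1[C@H]1[C@@H](C)[C@@H]1C=O | intermediate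
15 | (dibromomethyl)trimethylsilane | C[Si](C)(C)C(Br)Br | starting material
16 | 2-methoxy-6-methyl-5-[(1S,2S,3S)-2-methyl-3-[(E)-2-(trimethylsilyl)ethenyl]cyclopropyl]-4-[2-(trimethylsilyl)ethoxy]cyclohepta-2,4,6-trien-1-one | Cc1cc(=O)c(OC)cc(OCC[Si](C)(C)C)c1[C@H]1[C@@H](C)[C@@H]1/C=C/[Si](C)(C)C | intermediate
17 | 4-hydroxy-2-methoxy-6-methyl-5-[(1S,2S,3S)-2-methyl-3-[(E)-2-(trimethylsilyl)ethenyl]cyclopropyl]cyclohepta-2,4,6-trien-1-one | Cc1cc(=O)c(OC)cc(O)c1[C@H]1[C@@H](C)[C@@H]1/C=C/[Si](C)(C)C | intermediate
18 | (2R,3R)-8-methoxy-3,5-dimethyl-2-[(E)-2-(trimethylsilyl)ethenyl]-3,4-dihydrocyclohepta[b]pyran-7(2H)-one | Cc1cc(=O)c(OC)cc2c1C[C@@H](C)[C@H](/C=C/[Si](C)(C)C)O2 | intermediate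
19 | (2R,3R)-2-[(E)-2-iodoethenyl]-8-methoxy-3,5-dimethyl-3,4-dihydrocyclohepta[b]pyran-7(2H)-one | Cc1cc(=O)c(OC)cc2c1C[C@@H](C)[C@H](/C=C/I)O2 | intermediate
20 | (S)-but-3-ene-1,2-diol | C=C[C@H](O)CO | starting material
21 | (S)-1-(trityloxy)but-3-en-2-ol | C=C[C@H](O)COC(c1ccccc1)(c1ccccc1)c1ccccc1 | intermediate
22 | B-alkyl-9-BBN adduct of 21, hydroxyl held as its 9-BBN borinate, (S) | C1CCC2CCCC1B2CC[C@H](OB1C2CCCC1CCC2)COC(c1ccccc1)(c1ccccc1)c1ccccc1 | intermediate
23 | 5-[(3S)-3-hydroxy-4-(trityloxy)butyl]-2-methoxy-6-methyl-4-[2-(trimethylsilyl)ethoxy]cyclohepta-2,4,6-trien-1-one | Cc1cc(=O)c(OC)cc(OCC[Si](C)(C)C)c1CC[C@H](O)COC(c1ccccc1)(c1ccccc1)c1ccccc1 | intermediate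
24 | 4-hydroxy-5-[(3S)-3-hydroxy-4-(trityloxy)butyl]-2-methoxy-6-methylcyclohepta-2,4,6-trien-1-one | Cc1cc(=O)c(OC)cc(O)c1CC[C@H](O)COC(c1ccccc1)(c1ccccc1)c1ccccc1 | intermediate
25 | (2R)-8-methoxy-5-methyl-2-[(trityloxy)methyl]-3,4-dihydrocyclohepta[b]pyran-7(2H)-one | c1ccccc1C(c1ccccc1)(c1ccccc1)OC[C@H]1CCc2c(C)cc(=O)c(OC)cc2O1 | intermediate
26 | (2R)-2-(hydroxymethyl)-8-methoxy-5-methyl-3,4-dihydrocyclohepta[b]pyran-7(2H)-one | OC[C@H]1CCc2c(C)cc(=O)c(OC)cc2O1 | intermediate
27 | (2R)-8-methoxy-5-methyl-7-oxo-2,3,4,7-tetrahydrocyclohepta[b]pyran-2-carbaldehyde | O=C[C@H]1CCc2c(C)cc(=O)c(OC)cc2O1 | intermediate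
28 | dibromomethane | BrCBr | starting material
29 | tributyltin chloride | CCCC[Sn](Cl)(CCCC)CCCC | starting material
30 | dibromomethyllithium | [Li]C(Br)Br | intermediate
31 | (dibromomethyl)tributylstannane | CCCC[Sn](CCCC)(CCCC)C(Br)Br | intermediate
32 | (2R)-8-methoxy-5-methyl-2-[(E)-2-(tributylstannyl)ethenyl]-3,4-dihydrocyclohepta[b]pyran-7(2H)-one | CCCC[Sn](CCCC)(CCCC)/C=C/[C@H]1CCc2c(C)cc(=O)c(OC)cc2O1 | intermediate
33 | (2R,3R)-8-methoxy-2-[(1E,3E)-4-[(2R)-8-methoxy-5-methyl-7-oxo-2,3,4,7-tetrahydrocyclohepta[b]pyran-2-yl]buta-1,3-dien-1-yl]-3,5-dimethyl-3,4-dihydrocyclohepta[b]pyran-7(2H)-one | Cc1cc(=O)c(OC)cc2c1C[C@@H](C)[C@H](/C=C/C=C/[C@H]1CCc3c(C)cc(=O)c(OC)cc3O1)O2 | intermediate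
34 | (2R,3R)-8-hydroxy-2-[(1E,3E)-4-[(2R)-8-hydroxy-5-methyl-7-oxo-2,3,4,7-tetrahydrocyclohepta[b]pyran-2-yl]buta-1,3-dien-1-yl]-3,5-dimethyl-3,4-dihydrocyclohepta[b]pyran-7(2H)-one | Cc1cc(=O)c(O)cc2c1C[C@@H](C)[C@H](/C=C/C=C/[C@H]1CCc3c(C)cc(=O)c(O)cc3O1)O2 | target

Total step count: 23. Longest linear sequence: 15 steps (steps 1 to 13, then 22 and 23).

Least certain steps

**Step 12 (key step).** The tropone may be too weak an acceptor for the C–C oxidative addition. The zwitterion may also recombine at carbon to a cyclopentene or lose a β-hydrogen to a diene before proton transfer and O-attack. A fallback by known chemistry sets out from 9 and returns at 18, generating the same allylpalladium intermediate by ordinary ionisation of an allylic carbonate: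
- (S)-tert-butyl(3-iodo-2-methylpropoxy)dimethylsilane F1, made from methyl (S)-3-hydroxy-2-methylpropanoate by silylation, ester reduction and iodination, is converted with t-BuLi and B-methoxy-9-BBN into its borinate and coupled with 9 (Pd(dppf)Cl2, K3PO4) to give silyl ether F2.
- HF·pyridine frees primary alcohol F3, and Dess–Martin oxidation gives the α-methyl aldehyde F4.
- Nozaki–Hiyama–Kishi addition of (E)-(2-bromoethenyl)trimethylsilane (CrCl2, NiCl2 cat.) gives allylic alcohol F5 as a mixture of carbinol epimers, which is of no consequence.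
- Methyl chloroformate and pyridine give carbonate F6, and Bu4NF unmasks hydroxytropone carbonate F7.
- Pd(PPh3)4 then effects an intramolecular Tsuji–Trost etherification; both epimers pass through the same allyl complex and close to the trans pyran 18.

**Step 8.** The Lewis-basic tropone carbonyl may sequester the zinc carbenoid, and addition to a twisted, electron-poor alkene may be slow, with loss of facial and methyl-orientation selectivity. The fallback sets out from 9 and returns at 13 by building the ring before the tropone is attached. Purchased (E)-3-(4,4,5,5-tetramethyl-1,3,2-dioxaborolan-2-yl)prop-2-en-1-ol is cyclopropanated under the same conditions to the cyclopropylboronate F8 (methyl cis to boron, hydroxymethyl trans to both). A stereoretentive Suzuki–Miyaura coupling of F8 with 9 (Pd(OAc)2, SPhos, K3PO4) then gives 13.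

**Step 5.** The silylethyl group may be lost through an oxocarbenium pathway, or the dione may undergo C–C cleavage, in competition with enolisation and electrocyclic opening. The fallback sets out from 6 and returns at 8 in separate stages. Mono-oxidation (one equivalent of Dess–Martin periodinane) gives α-hydroxy ketone F9. DBU then opens the cyclopropane by vinylogous elimination of bromide to the bromo hydroxy cycloheptadienone F10. Oxidation of the remaining carbinol and tautomerisation give 8.

**Step 6.** The ambident tropolonate may be alkylated without site selectivity, which halves the throughput. The fallback sets out from 8 and returns at 9. The unwanted regioisomer, 5-bromo-2-methoxy-4-methyl-6-[2-(trimethylsilyl)ethoxy]cyclohepta-2,4,6-trien-1-one F11, is separated, hydrolysed back to 8 with dilute KOH and methylated again, so that material is recycled and not lost.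

**Step 23.** Hydroxide may add at the ring-oxygen-bearing carbon and open a pyran, or the dienylic ethers may decay during the slower second hydrolysis. The fallback sets out from 19 and 32 and returns at 34, moving the hydrolysis to the fragments and leaving a mild acyl transfer for the end:
- 19 is hydrolysed to tropolone F12 and acetylated (Ac2O, pyridine) to acetate F13.
- 32 is hydrolysed to tropolone F14 and acetylated to acetate F15.
- Coupling of F13 and F15 with CuTC gives bis(acetate) F16; the acetyl groups shuttle between the two tropolone oxygens, so no regiochemical question arises.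
- K2CO3 in methanol at 0 °C then releases 34.

Further compounds

F1 | step 12 | (S)-tert-butyl(3-iodo-2-methylpropoxy)dimethylsilane | IC[C@@H](C)CO[Si](C)(C)C(C)(C)C
F2 | step 12 | 5-[(2R)-3-(tert-butyldimethylsilyloxy)-2-methylpropyl]-2-methoxy-6-methyl-4-[2-(trimethylsilyl)ethoxy]cyclohepta-2,4,6-trien-1-one | Cc1cc(=O)c(OC)cc(OCC[Si](C)(C)C)c1C[C@@H](C)CO[Si](C)(C)C(C)(C)C
F3 | step 12 | 5-[(2R)-3-hydroxy-2-methylpropyl]-2-methoxy-6-methyl-4-[2-(trimethylsilyl)ethoxy]cyclohepta-2,4,6-trien-1-one | Cc1cc(=O)c(OC)cc(OCC[Si](C)(C)C)c1C[C@@H](C)CO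
F4 | step 12 | (2R)-2-methyl-3-[tropon-5-yl]propanal carrying 2-methoxy, 6-methyl and 4-[2-(trimethylsilyl)ethoxy] groups on the tropone | Cc1cc(=O)c(OC)cc(OCC[Si](C)(C)C)c1C[C@@H](C)C=O
F5 | step 12 | 5-[(2R,4E)-3-hydroxy-2-methyl-5-(trimethylsilyl)pent-4-en-1-yl]-2-methoxy-6-methyl-4-[2-(trimethylsilyl)ethoxy]cyclohepta-2,4,6-trien-1-one, both carbinol epimers | Cc1cc(=O)c(OC)cc(OCC[Si](C)(C)C)c1C[C@@H](C)C(O)/C=C/[Si](C)(C)C
F6 | step 12 | methyl carbonate of F5, both epimers | Cc1cc(=O)c(OC)cc(OCC[Si](C)(C)C)c1C[C@@H](C)C(OC(=O)OC)/C=C/[Si](C)(C)C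
F7 | step 12 | methyl carbonate of the free 4-hydroxytropone, both epimers | Cc1cc(=O)c(OC)cc(O)c1C[C@@H](C)C(OC(=O)OC)/C=C/[Si](C)(C)C
F8 | step 8 | [2-methyl-3-(4,4,5,5-tetramethyl-1,3,2-dioxaborolan-2-yl)cyclopropyl]methanol, methyl cis to boron, hydroxymethyl trans to both, configured as in 13 | CC1(C)OB(OC1(C)C)[C@H]1[C@@H](C)[C@@H]1CO
F9 | step 5 | racemic 7,7-dibromo-4-hydroxy-1-methyl-6-[2-(trimethylsilyl)ethoxy]bicyclo[4.1.0]heptan-3-one (one enantiomer drawn) | C[C@]12CC(=O)[C@H](O)C[C@@]1(OCC[Si](C)(C)C)C2(Br)Br
F10 | step 5 | racemic 4-bromo-7-hydroxy-3-methyl-5-[2-(trimethylsilyl)ethoxy]cyclohepta-2,4-dien-1-one | CC1=CC(=O)C(O)CC(OCC[Si](C)(C)C)=C1Br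
F11 | step 6 | 5-bromo-2-methoxy-4-methyl-6-[2-(trimethylsilyl)ethoxy]cyclohepta-2,4,6-trien-1-one | Cc1cc(OC)c(=O)cc(OCC[Si](C)(C)C)c1Br
F12 | step 23 | (2R,3R)-8-hydroxy-2-[(E)-2-iodoethenyl]-3,5-dimethyl-3,4-dihydrocyclohepta[b]pyran-7(2H)-one | Cc1cc(=O)c(O)cc2c1C[C@@H](C)[C@H](/C=C/I)O2
F13 | step 23 | acetate of F12 | Cc1cc(=O)c(OC(C)=O)cc2c1C[C@@H](C)[C@H](/C=C/I)O2
F14 | step 23 | (2R)-8-hydroxy-5-methyl-2-[(E)-2-(tributylstannyl)ethenyl]-3,4-dihydrocyclohepta[b]pyran-7(2H)-one | CCCC[Sn](CCCC)(CCCC)/C=C/[C@H]1CCc2c(C)cc(=O)c(O)cc2O1
F15 | step 23 | acetate of F14 | CCCC[Sn](CCCC)(CCCC)/C=C/[C@H]1CCc2c(C)cc(=O)c(OC(C)=O)cc2O1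
F16 | step 23 | bis(acetate) of 34 | Cc1cc(=O)c(OC(C)=O)cc2c1C[C@@H](C)[C@H](/C=C/C=C/[C@H]1CCc3c(C)cc(=O)c(OC(C)=O)cc3O1)O2
A1 | alternative 1 | dienyl diacid with both bromo-methoxytropone ethers and all three stereocentres | OC(=O)[C@@H](C)[C@H](/C=C/C=C/[C@H](Oc1cc(OC)c(=O)cc(C)c1Br)CC(=O)O)Oc1cc(OC)c(=O)cc(C)c1Br
A2 | alternative 2 | (2R)-2-[(tert-butyldimethylsilyloxy)methyl]-8-methoxy-5-methyl-3,4-dihydrocyclohepta[b]pyran-7(2H)-one | CC(C)(C)[Si](C)(C)OC[C@H]1CCc2c(C)cc(=O)c(OC)cc2O1
A3 | alternative 2 | (2R)-5-acetyl-2-[(tert-butyldimethylsilyloxy)methyl]-3,4-dihydro-2H-pyran-6-carbaldehyde | CC(C)(C)[Si](C)(C)OC[C@H]1CCC(C(C)=O)=C(C=O)O1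
A4 | alternative 2 | dimethyl (1-methoxy-2-oxopropyl)phosphonate | COC(C(C)=O)P(=O)(OC)OC
A5 | alternative 3 | target bis(methyl ether), identical with 33 | Cc1cc(=O)c(OC)cc2c1C[C@@H](C)[C@H](/C=C/C=C/[C@H]1CCc3c(C)cc(=O)c(OC)cc3O1)O2
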